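**Plan**

1. Numbering used throughout: cyclohexene C1 (carries the aroyl group), C2 (carries chalcone ring A), C3=C4(CH3), C5, C6 (carries the 2,4-dihydroxyphenyl group); C3' is the carbon of ring A that lies between its two hydroxyls.
2. Retrosynthesis: cut first the chalcone Cα=Cβ bond (aldol), then the C2–C3' bond (Friedel–Crafts allylic arylation of a resorcinol by a cyclohexenyl cation), then C1–C2 and C5–C6 (Diels–Alder of acetylated morachalcone A with 1-acetoxy-3-methylbutadiene).
3. Enabling feature: C2 is allylic to the C3=C4(CH3) alkene, so a C2–C3–C4 allyl cation (tertiary at C4) is available, and C3' is flanked by two phenolic hydroxyls; the union is of the cannabidiol type, and the all-trans, all-equatorial C1/C2/C6 array is the most stable one.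
4. Forward: prenylated chalcone (aldol), cyclohexene ring (Diels–Alder, step 8), aryl–C2 bond (step 10), debromination, second chalcone by aldol with global deacetylation.
5. Stereochemistry: C1 and C6 come from the chiral borate-catalysed Diels–Alder reaction (trans from the E-alkene); C2 is set in step 10 by the C1 aroyl group (aryl enters anti); C1 stays epimerisable and rests trans.
6. Helpers: the C2 acetoxy group (oxidation level and leaving group), bromine at C5' of the nucleophile (blocks the competing ring position) and aryl acetates (deactivate the other rings); they leave in steps 10, 11 and 12.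

Key step: step 10

Assumption: the BINOL enantiomer is taken to be the one whose borate delivers the diene to the face of the chelated chalcone that gives the (1S,6R) adduct.
Assumption: 1-(5-bromo-2,4-dihydroxyphenyl)ethanone (14) is taken as a purchased building block; it is otherwise accessible by monobromination of 1.

**Step 1**
Reactants: 1 1-(2,4-dihydroxyphenyl)ethanone; 2 1-bromo-3-methylbut-2-ene
Product: 3 1-[2,4-dihydroxy-3-(3-methylbut-2-en-1-yl)phenyl]ethanone
Conditions: KOH (10% aq.), 0 °C → rt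
Reagents that add atoms: none
Why: Aqueous KOH generates the ambident phenoxide, whose C-alkylation by the allylic bromide (phenoxide C-prenylation) should take place preferentially at C3 between the two oxygens, the isomers being removed by chromatography.

**Step 2**
Reactants: 3 1-[2,4-dihydroxy-3-(3-methylbut-2-en-1-yl)phenyl]ethanone
Product: 4 1-[2-hydroxy-4-(methoxymethoxy)-3-(3-methylbut-2-en-1-yl)phenyl]ethanone
Conditions: MOMCl (1.2 equiv), K2CO3, acetone, 0 °C → rt
Reagents that add atoms: chloromethyl methyl ether, COCCl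
Why: The 2-hydroxyl is held in a hydrogen bond to the ketone, so Williamson-type O-alkylation (MOM protection) should occur only at the 4-hydroxyl.

**Step 3**
Reactants: 5 2,4-dihydroxybenzaldehyde
Product: 6 2,4-bis(methoxymethoxy)benzaldehyde
Conditions: MOMCl (2.5 equiv), iPr2NEt, CH2Cl2, 0 °C → rt
Reagents that add atoms: chloromethyl methyl ether, COCCl
Why: Twofold O-alkylation with the α-chloro ether (MOM protection) keeps the aldehyde electrophilic under the basic condensation that follows.

**Step 4**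
Reactants: 4 1-[2-hydroxy-4-(methoxymethoxy)-3-(3-methylbut-2-en-1-yl)phenyl]ethanone; 6 2,4-bis(methoxymethoxy)benzaldehyde
Product: 7 (E)-3-[2,4-bis(methoxymethoxy)phenyl]-1-[2-hydroxy-4-(methoxymethoxy)-3-(3-methylbut-2-en-1-yl)phenyl]prop-2-en-1-one
Conditions: KOH (aq.), EtOH, rt
Reagents that add atoms: none
Why: Claisen–Schmidt aldol condensation of the methyl ketone enolate with the non-enolisable aldehyde, followed by dehydration, should give the thermodynamically favoured E-enone.

**Step 5**
Reactants: 7 (E)-3-[2,4-bis(methoxymethoxy)phenyl]-1-[2-hydroxy-4-(methoxymethoxy)-3-(3-methylbut-2-en-1-yl)phenyl]prop-2-en-1-one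
Product: 8 (E)-1-[2,4-dihydroxy-3-(3-methylbut-2-en-1-yl)phenyl]-3-(2,4-dihydroxyphenyl)prop-2-en-1-one (morachalcone A)
Conditions: HCl (3 M aq.), MeOH, rt → 40 °C
Reagents that add atoms: none
Why: Acid-catalysed transacetalisation to methanol removes the three MOM groups under conditions mild enough to leave the prenyl group and the enone intact.

**Step 6**
Reactants: 8 (E)-1-[2,4-dihydroxy-3-(3-methylbut-2-en-1-yl)phenyl]-3-(2,4-dihydroxyphenyl)prop-2-en-1-one
Product: 9 (E)-3-(2,4-diacetoxyphenyl)-1-[4-acetoxy-2-hydroxy-3-(3-methylbut-2-en-1-yl)phenyl]prop-2-en-1-one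
Conditions: Ac2O (3.2 equiv), pyridine, CH2Cl2, 0 °C
Reagents that add atoms: acetic anhydride, CC(=O)OC(C)=O
Why: O-Acylation of the three free phenols; the chelated 2'-hydroxyl is far less nucleophilic and should stay free for boron chelation in step 8.

**Step 7**
Reactants: 10 3-methylbut-2-enal
Product: 11 (E)-3-methylbuta-1,3-dien-1-yl acetate
Conditions: Ac2O, KOAc, 120 °C, then distillation
Reagents that add atoms: acetic anhydride, CC(=O)OC(C)=O
Why: Vinylogous enolisation of the enal toward a γ-methyl group and O-acetylation (dienol acetate formation) should give the E-dienyl acetate.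

**Step 8**
Reactants: 9 (E)-3-(2,4-diacetoxyphenyl)-1-[4-acetoxy-2-hydroxy-3-(3-methylbut-2-en-1-yl)phenyl]prop-2-en-1-one; 11 (E)-3-methylbuta-1,3-dien-1-yl acetate
Product: 12 (1S,6R)-1-[4-acetoxy-2-hydroxy-3-(3-methylbut-2-en-1-yl)benzoyl]-6-(2,4-diacetoxyphenyl)-4-methylcyclohex-3-en-2-yl acetate (both C2 epimers)
Conditions: B(OPh)3 (20 mol %), BINOL (20 mol %) of the handedness that gives the (1S,6R) adduct, 4 Å MS, PhCF3, rt
Reagents that add atoms: none
Why: Diels–Alder reaction of the boron-chelated 2'-hydroxychalcone under chiral BINOL borate catalysis: the diene CH2 terminus (largest HOMO coefficient through the 1-acetoxy and 3-methyl groups) bonds to the β-carbon, the E-alkene fixes C1 and C6 trans, the chiral borate shields one face of the chelate and sets both centres absolutely, and the configuration at C2 is of no consequence because it is erased in step 10.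

**Step 9**
Reactants: 12 (1S,6R)-1-[4-acetoxy-2-hydroxy-3-(3-methylbut-2-en-1-yl)benzoyl]-6-(2,4-diacetoxyphenyl)-4-methylcyclohex-3-en-2-yl acetate
Product: 13 (1S,6R)-1-[2,4-diacetoxy-3-(3-methylbut-2-en-1-yl)benzoyl]-6-(2,4-diacetoxyphenyl)-4-methylcyclohex-3-en-2-yl acetate (both C2 epimers)
Conditions: Ac2O, pyridine, DMAP (cat.), 0 °C → rt
Reagents that add atoms: acetic anhydride, CC(=O)OC(C)=O
Why: DMAP-catalysed acylation of the chelated phenol removes the one hydroxyl that could close a chromanone ring onto C2 or form a chroman with the prenyl group in step 10; the weak base should not eliminate the β-acetoxy ketone.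

**Step 10**
Reactants: 13 (1S,6R)-1-[2,4-diacetoxy-3-(3-methylbut-2-en-1-yl)benzoyl]-6-(2,4-diacetoxyphenyl)-4-methylcyclohex-3-en-2-yl acetate; 14 1-(5-bromo-2,4-dihydroxyphenyl)ethanone
Product: 16 (1S,2S,6R)-2-(3-acetyl-5-bromo-2,6-dihydroxyphenyl)-1-[2,4-diacetoxy-3-(3-methylbut-2-en-1-yl)benzoyl]-6-(2,4-diacetoxyphenyl)-4-methylcyclohex-3-ene, via allyl cation 15 (not isolated)
Conditions: 14 (2 equiv), Sc(OTf)3 (15 mol %), CH2Cl2/MeNO2, −20 → 0 °C
Reagents that add atoms: none
Why: The Lewis acid ionises the allylic acetate of either C2 epimer of 13 to the same C2–C3–C4 allyl cation 15 (tertiary at the methyl-bearing C4), which is captured at C2 by C3 of the resorcinol ring of 14, and loss of a proton restores the arene (Friedel–Crafts allylic alkylation). The closest known reaction type is the acid-mediated union of resorcinols, including halogen-blocked ones, with cyclic terpenyl allyl cations in cannabidiol-type syntheses. No ring is closed. The new stereocentre C2 is controlled by the adjacent C1 aroyl group: the arene should enter anti to it, which gives the trans-diequatorial and, with C6, the all-trans arrangement that is also the most stable one, while C1 and C6 from step 8 are not touched. The step needs three selectivities: attack at the secondary allyl terminus C2 instead of C4 (it keeps the trisubstituted C3=C4 alkene and avoids a quaternary centre), attack by C3 of the arene (bromine occupies C5, the position para to the 2-hydroxyl, so the carbon between the two hydroxyls is the only activated one left), and reaction of 14 only (all aryl rings of 13 are acetylated and deactivated, and O-allylation of a phenol is reversible under the Lewis acid whereas C-arylation is not). Low temperature and excess 14 should keep loss of the C1 proton to a dienone and acid-induced phenol–alkene cyclisation behind.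

**Step 11**
Reactants: 16 (1S,2S,6R)-2-(3-acetyl-5-bromo-2,6-dihydroxyphenyl)-1-[2,4-diacetoxy-3-(3-methylbut-2-en-1-yl)benzoyl]-6-(2,4-diacetoxyphenyl)-4-methylcyclohex-3-ene
Product: 17 (1S,2S,6R)-2-(3-acetyl-2,6-dihydroxyphenyl)-1-[2,4-diacetoxy-3-(3-methylbut-2-en-1-yl)benzoyl]-6-(2,4-diacetoxyphenyl)-4-methylcyclohex-3-ene
Conditions: Pd(OAc)2 (5 mol %), PPh3 (20 mol %), HCO2Na, DMF, 80 °C
Reagents that add atoms: none
Why: Palladium-catalysed transfer hydrogenolysis of the aryl bromide (oxidative addition to zerovalent palladium, formate exchange, decarboxylation, C–H reductive elimination) uses no dihydrogen, so the alkenes should be spared.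

**Step 12**
Reactants: 17 (1S,2S,6R)-2-(3-acetyl-2,6-dihydroxyphenyl)-1-[2,4-diacetoxy-3-(3-methylbut-2-en-1-yl)benzoyl]-6-(2,4-diacetoxyphenyl)-4-methylcyclohex-3-ene; 18 4-hydroxybenzaldehyde
Product: 20 CNP0283121.2, via pentaphenol methyl ketone 19 (not isolated)
Conditions: KOH (50% aq.), EtOH, rt; then AcOH to pH 5
Reagents that add atoms: none
Why: Saponification of the four aryl acetates gives 19, whose only methyl ketone undergoes Claisen–Schmidt condensation with the aldehyde to the E-chalcone, and the base lets C1 rest in the all-trans arrangement.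

**Compound list**

1 | 1-(2,4-dihydroxyphenyl)ethanone | CC(=O)c1ccc(O)cc1O | starting material
2 | 1-bromo-3-methylbut-2-ene (prenyl bromide) | CC(C)=CCBr | starting material
3 | 1-[2,4-dihydroxy-3-(3-methylbut-2-en-1-yl)phenyl]ethanone | CC(=O)c1ccc(O)c(CC=C(C)C)c1O | intermediate
4 | 1-[2-hydroxy-4-(methoxymethoxy)-3-(3-methylbut-2-en-1-yl)phenyl]ethanone | CC(=O)c1ccc(OCOC)c(CC=C(C)C)c1O | intermediate
5 | 2,4-dihydroxybenzaldehyde | O=Cc1ccc(O)cc1O | starting material
6 | 2,4-bis(methoxymethoxy)benzaldehyde | COCOc1ccc(C=O)c(OCOC)c1 | intermediate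
7 | (E)-3-[2,4-bis(methoxymethoxy)phenyl]-1-[2-hydroxy-4-(methoxymethoxy)-3-(3-methylbut-2-en-1-yl)phenyl]prop-2-en-1-one | COCOc1ccc(/C=C/C(=O)c2ccc(OCOC)c(CC=C(C)C)c2O)c(OCOC)c1 | intermediate
8 | (E)-1-[2,4-dihydroxy-3-(3-methylbut-2-en-1-yl)phenyl]-3-(2,4-dihydroxyphenyl)prop-2-en-1-one (morachalcone A) | CC(C)=CCc1c(O)ccc(C(=O)/C=C/c2ccc(O)cc2O)c1O | intermediate
9 | (E)-3-(2,4-diacetoxyphenyl)-1-[4-acetoxy-2-hydroxy-3-(3-methylbut-2-en-1-yl)phenyl]prop-2-en-1-one | CC(C)=CCc1c(OC(C)=O)ccc(C(=O)/C=C/c2ccc(OC(C)=O)cc2OC(C)=O)c1O | intermediate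
10 | 3-methylbut-2-enal | CC(C)=CC=O | starting material
11 | (E)-3-methylbuta-1,3-dien-1-yl acetate | CC(=O)O/C=C/C(C)=C | intermediate
12 | (1S,6R)-1-[4-acetoxy-2-hydroxy-3-(3-methylbut-2-en-1-yl)benzoyl]-6-(2,4-diacetoxyphenyl)-4-methylcyclohex-3-en-2-yl acetate, both C2 epimers | CC(C)=CCc1c(OC(C)=O)ccc(C(=O)[C@@H]2C(OC(C)=O)C=C(C)C[C@H]2c2ccc(OC(C)=O)cc2OC(C)=O)c1O | intermediate
13 | (1S,6R)-1-[2,4-diacetoxy-3-(3-methylbut-2-en-1-yl)benzoyl]-6-(2,4-diacetoxyphenyl)-4-methylcyclohex-3-en-2-yl acetate, both C2 epimers | CC(C)=CCc1c(OC(C)=O)ccc(C(=O)[C@@H]2C(OC(C)=O)C=C(C)C[C@H]2c2ccc(OC(C)=O)cc2OC(C)=O)c1OC(C)=O | intermediate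
14 | 1-(5-bromo-2,4-dihydroxyphenyl)ethanone | CC(=O)c1cc(Br)c(O)cc1O | starting material
15 | C2–C3–C4 allyl cation from 13 after loss of acetate (drawn with the charge at C4; C1 and C6 as in 13) | CC(C)=CCc1c(OC(C)=O)ccc(C(=O)[C@@H]2C=C[C+](C)C[C@H]2c2ccc(OC(C)=O)cc2OC(C)=O)c1OC(C)=O | intermediate (not isolated)
16 | (1S,2S,6R)-2-(3-acetyl-5-bromo-2,6-dihydroxyphenyl)-1-[2,4-diacetoxy-3-(3-methylbut-2-en-1-yl)benzoyl]-6-(2,4-diacetoxyphenyl)-4-methylcyclohex-3-ene, all-trans | CC(C)=CCc1c(OC(C)=O)ccc(C(=O)[C@@H]2[C@@H](c3c(O)c(Br)cc(C(C)=O)c3O)C=C(C)C[C@H]2c2ccc(OC(C)=O)cc2OC(C)=O)c1OC(C)=O | intermediate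
17 | (1S,2S,6R)-2-(3-acetyl-2,6-dihydroxyphenyl)-1-[2,4-diacetoxy-3-(3-methylbut-2-en-1-yl)benzoyl]-6-(2,4-diacetoxyphenyl)-4-methylcyclohex-3-ene, all-trans | CC(C)=CCc1c(OC(C)=O)ccc(C(=O)[C@@H]2[C@@H](c3c(O)ccc(C(C)=O)c3O)C=C(C)C[C@H]2c2ccc(OC(C)=O)cc2OC(C)=O)c1OC(C)=O | intermediate
18 | 4-hydroxybenzaldehyde | O=Cc1ccc(O)cc1 | starting material
19 | (1S,2S,6R)-2-(3-acetyl-2,6-dihydroxyphenyl)-1-[2,4-dihydroxy-3-(3-methylbut-2-en-1-yl)benzoyl]-6-(2,4-dihydroxyphenyl)-4-methylcyclohex-3-ene | CC(C)=CCc1c(O)ccc(C(=O)[C@@H]2[C@@H](c3c(O)ccc(C(C)=O)c3O)C=C(C)C[C@H]2c2ccc(O)cc2O)c1O | intermediate (not isolated)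
20 | CNP0283121.2: (1S,2S,6R)-1-[2,4-dihydroxy-3-(3-methylbut-2-en-1-yl)benzoyl]-2-{2,6-dihydroxy-3-[(E)-3-(4-hydroxyphenyl)prop-2-enoyl]phenyl}-6-(2,4-dihydroxyphenyl)-4-methylcyclohex-3-ene, all-trans | CC(C)=CCc1c(O)ccc(C(=O)[C@@H]2[C@@H](c3c(O)ccc(C(=O)/C=C/c4ccc(O)cc4)c3O)C=C(C)C[C@H]2c2ccc(O)cc2O)c1O | target

**Step count and risks**

Total: 12 steps. Longest linear sequence: 10 steps (1, 2, 4, 5, 6, 8, 9, 10, 11, 12).

Step 10 (most likely to fail). What may go wrong: loss of the C1 proton from the cation, or of acetic acid from 13, to a conjugated dienone that no longer reacts with the right facial sense, or slow capture by the deactivated, crowded ring carbon. Fallback: a nickel-catalysed reductive cross-electrophile coupling, in which the aryl carbon is fixed by a carbon–iodine bond and no free cation is formed. It sets out from 1 and 13. Iodination of 1 (I2, HIO3, aq. EtOH) should place iodine between the two hydroxyls and give 1-(2,4-dihydroxy-3-iodophenyl)ethanone F1. Acetylation (Ac2O, pyridine, DMAP) gives 4-acetyl-2-iodo-1,3-phenylene diacetate F2. Coupling of F2 with 13 (NiBr2(dme) 10 mol %, 4,4'-di-tert-butyl-2,2'-bipyridine, Zn dust, DMA, rt → 40 °C) should join the aryl group to the less hindered terminus C2 of the allyl nickel intermediate on the face away from the C1 aroyl group and give the hexaacetate F3. Under the conditions of step 12, F3 is saponified to 19, where the fallback comes back to the route.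

Step 8. What may go wrong: a sluggish cycloaddition of the only moderately electron-rich dienyl acetate, with decomposition of the diene by the Lewis acid and erosion of facial selectivity if the mixture has to be warmed. Fallback: the more electron-rich silyl dienol ether. It sets out from 10 and 9. Silylation of 10 (TBSOTf, Et3N, Et2O, 0 °C) gives (E)-tert-butyl(dimethyl)[(3-methylbuta-1,3-dien-1-yl)oxy]silane F4. The same borate-catalysed Diels–Alder reaction with 9 at lower temperature should give the C2 silyl ether adduct F5. Acetylation as in step 9 gives its 2'-acetate F6. Under the conditions of step 10 the allylic silyl ether of F6 is ionised to the same cation 15, and the fallback comes back to the route at 16.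

Step 12. What may go wrong: a slow condensation, because both partners are present as electron-rich phenoxides, with base-induced degradation on long exposure. Fallback: the enone is built with a masked aldehyde phenol and unmasked in a separate mild step. It sets out from 17. Condensation with purchased 4-(oxan-2-yloxy)benzaldehyde (KOH, EtOH/H2O, rt; the acetates are cleaved in the same flask) should give the tetrahydropyranyl ether of the target F7. Acetal cleavage (PPTS, MeOH, rt) then returns to the route at 20.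

**Further compounds**

F1 | step 10 | 1-(2,4-dihydroxy-3-iodophenyl)ethanone | CC(=O)c1ccc(O)c(I)c1O
F2 | step 10 | 4-acetyl-2-iodo-1,3-phenylene diacetate | CC(=O)Oc1ccc(C(C)=O)c(OC(C)=O)c1I
F3 | step 10 | (1S,2S,6R)-2-(3-acetyl-2,6-diacetoxyphenyl)-1-[2,4-diacetoxy-3-(3-methylbut-2-en-1-yl)benzoyl]-6-(2,4-diacetoxyphenyl)-4-methylcyclohex-3-ene | CC(C)=CCc1c(OC(C)=O)ccc(C(=O)[C@@H]2[C@@H](c3c(OC(C)=O)ccc(C(C)=O)c3OC(C)=O)C=C(C)C[C@H]2c2ccc(OC(C)=O)cc2OC(C)=O)c1OC(C)=O
F4 | step 8 | (E)-tert-butyl(dimethyl)[(3-methylbuta-1,3-dien-1-yl)oxy]silane | C=C(C)/C=C/O[Si](C)(C)C(C)(C)C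
F5 | step 8 | (1S,6R)-1-[4-acetoxy-2-hydroxy-3-(3-methylbut-2-en-1-yl)benzoyl]-6-(2,4-diacetoxyphenyl)-4-methylcyclohex-3-en-2-yl tert-butyldimethylsilyl ether, both C2 epimers | CC(C)=CCc1c(OC(C)=O)ccc(C(=O)[C@@H]2C(O[Si](C)(C)C(C)(C)C)C=C(C)C[C@H]2c2ccc(OC(C)=O)cc2OC(C)=O)c1O
F6 | step 8 | (1S,6R)-1-[2,4-diacetoxy-3-(3-methylbut-2-en-1-yl)benzoyl]-6-(2,4-diacetoxyphenyl)-4-methylcyclohex-3-en-2-yl tert-butyldimethylsilyl ether, both C2 epimers | CC(C)=CCc1c(OC(C)=O)ccc(C(=O)[C@@H]2C(O[Si](C)(C)C(C)(C)C)C=C(C)C[C@H]2c2ccc(OC(C)=O)cc2OC(C)=O)c1OC(C)=O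
F7 | step 12 | 4-O-(oxan-2-yl) ether of the target at the 4-hydroxyphenyl ring (both acetal epimers) | CC(C)=CCc1c(O)ccc(C(=O)[C@@H]2[C@@H](c3c(O)ccc(C(=O)/C=C/c4ccc(OC5CCCCO5)cc4)c3O)C=C(C)C[C@H]2c2ccc(O)cc2O)c1O
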